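**Plan**

- Retrosynthesis: the ester C(=O)–O bond between the two C15 halves is cut first. Both halves are then traced to one cyclic β-keto ester 17 by removing the single carbon on C3a (the butenolide CH2 in the right half, the CH2O carbon of the carbinol in the left half).
- 17 is cut at the ring bond C7–C7a (2-benzofuranone numbering). C7 is both a ring carbon and the γ-carbon of the exocyclic (E)-2-(hydroxymethyl)propenoate, and C7a is the α-carbon of a 1,3-dicarbonyl (lactone C1=O, C3a at the ketone level). This is the retron of a phosphine-catalysed γ-umpolung addition to an allenoate.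
- Forward: (S)-limonene supplies the chain C3a–C4–C5–C6–C7 with the isopropyl centre. A ketene Wittig reaction makes the allenoate, and the phosphine closes the cyclohexanone ring and installs the complete side chain in one event.
- The right half then forms its butenolide ring (enol triflate, Stille hydroxymethylation, lactonisation) and the left half its carbinol (methylenation, dihydroxylation). Esterification and one deprotection finish the route.
- Stereochemistry: the isopropyl centre comes from limonene; C7 from 1,2-induction in the chair ring closure; C7a of the left half from thermodynamic control in the β-keto ester; the tertiary carbinol from equatorial osmylation; both E alkenes from the phosphine elimination.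

Key step: step 8

Remark on the chemistry: both halves of the target have the same absolute configuration at the isopropyl-bearing and side-chain-bearing ring carbons, so (S)-limonene serves both; 17 is drawn as its trans keto tautomer although it should equilibrate with its enol and its C1 epimer.

**Route**

Step 1
Reactants: 1 (S)-(−)-limonene
Product: 2 (4S)-1-methyl-4-(propan-2-yl)cyclohex-1-ene
Conditions: H2 (1 atm), RhCl(PPh3)3 (1 mol%), toluene/EtOH, rt
Reagents that add atoms: none
Why: Homogeneous hydrogenation with RhCl(PPh3)3 should reduce only the 1,1-disubstituted isopropenyl alkene and leave the trisubstituted ring alkene and the stereocentre untouched.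

Step 2
Reactants: 2 (4S)-1-methyl-4-(propan-2-yl)cyclohex-1-ene
Product: 4 (5S)-5-(2,2-dimethoxyethyl)-6-methylheptan-2-one, via keto aldehyde 3 (not isolated)
Conditions: O3, CH2Cl2, −78 °C; Me2S, −78 °C → rt; then MeOH, p-TsOH·H2O (cat.), rt; NaHCO3
Reagents that add atoms: ozone, [O-][O+]=O; methanol, CO
Why: Ozonolysis with reductive work-up cleaves the ring alkene to keto aldehyde 3, and acid-catalysed acetal formation in methanol should be selective for the aldehyde over the methyl ketone.

Step 3
Reactants: 4 (5S)-5-(2,2-dimethoxyethyl)-6-methylheptan-2-one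
Product: 5 (4S)-4-(2,2-dimethoxyethyl)-5-methylhexanoic acid
Conditions: Br2, NaOH, H2O/1,4-dioxane, 0 °C → rt; aq. NaHSO4 to pH 4, 0 °C
Reagents that add atoms: sodium hydroxide, [Na+].[OH-]
Why: The haloform reaction degrades the methyl ketone to the carboxylic acid under basic conditions that the acetal tolerates, which brings the future C3a to the acid level.

Step 4
Reactants: 5 (4S)-4-(2,2-dimethoxyethyl)-5-methylhexanoic acid; 6 3-tert-butoxy-3-oxopropanoic acid (mono-tert-butyl malonate)
Product: 8 tert-butyl (6S)-6-(2,2-dimethoxyethyl)-7-methyl-3-oxooctanoate, via acyl imidazole 7 (not isolated)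
Conditions: 1,1'-carbonyldiimidazole, THF, rt; then 6, MgCl2, Et3N, MeCN, rt → 40 °C; aq. NH4Cl
Reagents that add atoms: none
Why: Masamune–Brooks chain extension (acyl imidazole plus magnesium malonate half-ester, then decarboxylation) builds the β-keto ester under nearly neutral conditions, and the tert-butyl ester is chosen because it later resists lactonisation in the left half.

Step 5
Reactants: 8 tert-butyl (6S)-6-(2,2-dimethoxyethyl)-7-methyl-3-oxooctanoate
Product: 10 (3S)-8-tert-butoxy-6,8-dioxo-3-(propan-2-yl)octanoic acid, via aldehyde 9 (not isolated)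
Conditions: CrO3, H2SO4, H2O, acetone, 0 °C
Reagents that add atoms: water, O
Why: Aqueous chromic acid should hydrolyse the dimethyl acetal and oxidise the liberated aldehyde in the same flask (Jones oxidation), conditions that tert-butyl esters and β-keto esters withstand at 0 °C.

Step 6
Reactants: 11 tert-butyl (triphenylphosphoranylidene)acetate (2 equiv); 12 benzyl chloromethyl ether
Product: 13 tert-butyl 3-(benzyloxy)-2-(triphenylphosphoranylidene)propanoate
Conditions: toluene, 0 °C → rt; filtration of the phosphonium chloride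
Reagents that add atoms: none
Why: C-alkylation of the ester-stabilised phosphorane by the reactive chloromethyl ether, followed by transylidation with the second equivalent of 11, gives the α-substituted ylide.

Step 7
Reactants: 10 (3S)-8-tert-butoxy-6,8-dioxo-3-(propan-2-yl)octanoic acid; 13 tert-butyl 3-(benzyloxy)-2-(triphenylphosphoranylidene)propanoate
Product: 16 di-tert-butyl (5R)-2-[(benzyloxy)methyl]-8-oxo-5-(propan-2-yl)deca-2,3-dienedioate (both configurations of the allene axis), via acid chloride 14 (not isolated), via ketene 15 (not isolated)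
Conditions: 1-chloro-N,N,2-trimethylprop-1-en-1-amine, CH2Cl2, 0 °C → rt; then slow addition to 13 and Et3N, CH2Cl2, 0 °C → rt
Reagents that add atoms: none
Why: Dehydrochlorination of 14 gives ketene 15, which undergoes Wittig olefination at its C=O with 13 (ketene Wittig synthesis of allenoates); the ylide should trap the ketene faster than the weakly nucleophilic β-keto ester is acylated, and the allene axis needs no control because the next step erases it.

Step 8
Reactants: 16 di-tert-butyl (5R)-2-[(benzyloxy)methyl]-8-oxo-5-(propan-2-yl)deca-2,3-dienedioate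
Product: 17 tert-butyl (1S,5R,6S)-6-[(1E)-2-[(benzyloxy)methyl]-3-tert-butoxy-3-oxoprop-1-en-1-yl]-2-oxo-5-(propan-2-yl)cyclohexane-1-carboxylate
Conditions: PBu3 (20 mol%), AcOH (20 mol%), NaOAc (20 mol%), toluene (0.02 M), 60 °C
Reagents that add atoms: none
Why: Proposed new method: the phosphine should add to the central allene carbon C3 of 16 to give a phosphonium dienolate, which is protonated at C2 (AcOH as shuttle) to a vinylphosphonium that is electrophilic at the γ-carbon C4; the β-keto ester enolate (C9) attacks C4, and a proton shift followed by E1cB loss of PBu3 from the β-phosphonium ester enolate releases the conjugated enoate and the catalyst. The closest known reaction type is the phosphine-catalysed γ-umpolung addition of 1,3-dicarbonyl pronucleophiles to 2,3-allenoates and 2-alkynoates, together with its intramolecular ring closures by O- and N-nucleophiles; the intramolecular C–C version on an α,γ-disubstituted allenoate is the untested extension. The cyclohexanone ring closes in the 6-exo-trig mode, the carbanion attacking the C4=C3 vinylphosphonium with C3 staying outside the ring. The new stereocentre (C6 of 17) is controlled by the isopropyl-bearing centre: in the chair transition state the allylic C–H eclipses the vinylphosphonium (A(1,3) strain) and the isopropyl group and the forming side chain are both equatorial, giving the 5,6-trans product, while C1 is epimerisable and settles trans, and the allene axis is erased in the dienolate so both epimers of 16 converge. The E alkene should arise from antiperiplanar loss of the phosphine through the less strained rotamer and is also the thermodynamic isomer, reachable by reversible phosphine addition. The step needs γ-attack rather than β-attack or β′-pathways, which is secured by ring size (six against seven or eight), the poor leaving-group ability of benzyloxide and high dilution.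

Step 9
Reactants: 17 (cyclic β-keto ester from step 8)
Product: 18 tert-butyl (5R,6S)-6-[(1E)-2-[(benzyloxy)methyl]-3-tert-butoxy-3-oxoprop-1-en-1-yl]-5-(propan-2-yl)-2-[(trifluoromethanesulfonyl)oxy]cyclohex-1-ene-1-carboxylate
Conditions: Tf2O, i-Pr2NEt, CH2Cl2, −78 °C
Reagents that add atoms: trifluoromethanesulfonic anhydride, O=S(=O)(OS(=O)(=O)C(F)(F)F)C(F)(F)F
Why: O-sulfonylation of the β-keto ester enol gives the tetrasubstituted enol triflate conjugated with the ester, with no change at the two stereocentres.

Step 10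
Reactants: 18 (enol triflate from step 9); 19 (tributylstannyl)methanol
Product: 20 tert-butyl (5R,6S)-6-[(1E)-2-[(benzyloxy)methyl]-3-tert-butoxy-3-oxoprop-1-en-1-yl]-2-(hydroxymethyl)-5-(propan-2-yl)cyclohex-1-ene-1-carboxylate
Conditions: Pd(PPh3)4 (5 mol%), LiCl, 1,4-dioxane, 90 °C
Reagents that add atoms: none
Why: Stille coupling of the vinyl triflate with the hydroxymethyl stannane places the CH2OH carbon on C3a cis to the ester, and the tert-butyl ester should keep the product from lactonising before the next step.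

Step 11
Reactants: 20 (allylic alcohol from step 10)
Product: 22 (2E)-2-[(benzyloxy)methyl]-3-[(6R,7S)-1-oxo-6-(propan-2-yl)-1,3,4,5,6,7-hexahydro-2-benzofuran-7-yl]prop-2-enoic acid, via hydroxy diacid 21 (not isolated)
Conditions: TFA/CH2Cl2 (1:3), 0 °C → rt
Reagents that add atoms: none
Why: Acidolysis of both tert-butyl esters gives hydroxy diacid 21, whose ring acid and cis hydroxymethyl group should lactonise at once to the butenolide, while the benzyl ether is stable to TFA.

Step 12
Reactants: 17 (cyclic β-keto ester from step 8)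
Product: 23 tert-butyl (1S,5R,6S)-6-[(1E)-2-[(benzyloxy)methyl]-3-tert-butoxy-3-oxoprop-1-en-1-yl]-2-methylidene-5-(propan-2-yl)cyclohexane-1-carboxylate
Conditions: Zn, CH2Br2, TiCl4, THF/CH2Cl2, 0 °C → rt
Reagents that add atoms: dibromomethane, BrCBr
Why: The non-basic Zn/CH2Br2/TiCl4 reagent (Takai–Lombardo methylenation) should convert the readily enolised ketone of the trans keto tautomer into the exocyclic alkene without epimerising C1 or moving the double bond into conjugation.

Step 13
Reactants: 23 (exocyclic alkene from step 12)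
Product: 24 tert-butyl (1S,2S,5R,6S)-6-[(1E)-2-[(benzyloxy)methyl]-3-tert-butoxy-3-oxoprop-1-en-1-yl]-2-hydroxy-2-(hydroxymethyl)-5-(propan-2-yl)cyclohexane-1-carboxylate
Conditions: OsO4 (2 mol%), N-methylmorpholine N-oxide, acetone/H2O (8:1), 0 °C → rt
Reagents that add atoms: N-methylmorpholine N-oxide, C[N+]1([O-])CCOCC1 (oxygen relayed through OsO4); water, O
Why: Catalytic osmylation (Upjohn dihydroxylation) should choose the electron-rich 1,1-disubstituted alkene over the acrylate and approach from the equatorial side, away from the syn-axial hydrogens, which gives the equatorial tertiary OH and the axial CH2OH cis to the ester.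

Step 14
Reactants: 22 (butenolide acid from step 11); 24 (diol from step 13)
Product: 26 tert-butyl (1S,2S,5R,6S)-2-[({(2E)-2-[(benzyloxy)methyl]-3-[(6R,7S)-1-oxo-6-(propan-2-yl)-1,3,4,5,6,7-hexahydro-2-benzofuran-7-yl]prop-2-enoyl}oxy)methyl]-6-[(1E)-2-[(benzyloxy)methyl]-3-tert-butoxy-3-oxoprop-1-en-1-yl]-2-hydroxy-5-(propan-2-yl)cyclohexane-1-carboxylate, via mixed anhydride 25 (not isolated)
Conditions: 22, 2,4,6-trichlorobenzoyl chloride, Et3N, THF, rt; then 24, DMAP, toluene, rt
Reagents that add atoms: none
Why: Yamaguchi esterification through mixed anhydride 25 should acylate only the primary hydroxyl, since the tertiary one is too hindered and the tert-butyl ester does not lactonise.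

Step 15
Reactants: 26 (protected dimer from step 14)
Product: 27 (1S,2S,5R,6S)-6-[(1E)-2-carboxy-3-hydroxyprop-1-en-1-yl]-2-hydroxy-2-[({(2E)-2-(hydroxymethyl)-3-[(6R,7S)-1-oxo-6-(propan-2-yl)-1,3,4,5,6,7-hexahydro-2-benzofuran-7-yl]prop-2-enoyl}oxy)methyl]-5-(propan-2-yl)cyclohexane-1-carboxylic acid (target)
Conditions: BCl3, pentamethylbenzene, CH2Cl2, −78 → 0 °C; then H2O
Reagents that add atoms: none
Why: BCl3 should cleave the two benzyl ethers (benzyl cation trapped by pentamethylbenzene) and the two tert-butyl esters by alkyl–oxygen fission, while the primary alkyl ester, the butenolide, the alkenes and the inductively deactivated tertiary alcohol offer no stabilised cation and should survive.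

**Compound list**

1 | (S)-(−)-limonene, (4S)-1-methyl-4-(prop-1-en-2-yl)cyclohex-1-ene | CC1=CC[C@H](CC1)C(C)=C | starting material
2 | (4S)-1-methyl-4-(propan-2-yl)cyclohex-1-ene | CC1=CC[C@H](CC1)C(C)C | intermediate
3 | (3S)-6-oxo-3-(propan-2-yl)heptanal | O=CC[C@H](CCC(C)=O)C(C)C | intermediate (not isolated)
4 | (5S)-5-(2,2-dimethoxyethyl)-6-methylheptan-2-one | COC(OC)C[C@H](CCC(C)=O)C(C)C | intermediate
5 | (4S)-4-(2,2-dimethoxyethyl)-5-methylhexanoic acid | COC(OC)C[C@H](CCC(=O)O)C(C)C | intermediate
6 | 3-tert-butoxy-3-oxopropanoic acid | OC(=O)CC(=O)OC(C)(C)C | starting material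
7 | 1-[(4S)-4-(2,2-dimethoxyethyl)-5-methylhexanoyl]-1H-imidazole | COC(OC)C[C@H](CCC(=O)n1ccnc1)C(C)C | intermediate (not isolated)
8 | tert-butyl (6S)-6-(2,2-dimethoxyethyl)-7-methyl-3-oxooctanoate | COC(OC)C[C@H](CCC(=O)CC(=O)OC(C)(C)C)C(C)C | intermediate
9 | tert-butyl (6S)-7-methyl-3-oxo-6-(2-oxoethyl)octanoate | O=CC[C@H](CCC(=O)CC(=O)OC(C)(C)C)C(C)C | intermediate (not isolated)
10 | (3S)-8-tert-butoxy-6,8-dioxo-3-(propan-2-yl)octanoic acid | OC(=O)C[C@H](CCC(=O)CC(=O)OC(C)(C)C)C(C)C | intermediate
11 | tert-butyl (triphenylphosphoranylidene)acetate | CC(C)(C)OC(=O)C=P(c1ccccc1)(c1ccccc1)c1ccccc1 | starting material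
12 | benzyl chloromethyl ether | ClCOCc1ccccc1 | starting material
13 | tert-butyl 3-(benzyloxy)-2-(triphenylphosphoranylidene)propanoate | CC(C)(C)OC(=O)C(COCc1ccccc1)=P(c1ccccc1)(c1ccccc1)c1ccccc1 | intermediate
14 | tert-butyl (6S)-6-(2-chloro-2-oxoethyl)-7-methyl-3-oxooctanoate | ClC(=O)C[C@H](CCC(=O)CC(=O)OC(C)(C)C)C(C)C | intermediate (not isolated)
15 | tert-butyl (6R)-7-methyl-3-oxo-6-(2-oxoethenyl)octanoate | O=C=C[C@H](CCC(=O)CC(=O)OC(C)(C)C)C(C)C | intermediate (not isolated)
16 | di-tert-butyl (5R)-2-[(benzyloxy)methyl]-8-oxo-5-(propan-2-yl)deca-2,3-dienedioate (allene axis not defined) | CC(C)(C)OC(=O)C(COCc1ccccc1)=C=C[C@H](CCC(=O)CC(=O)OC(C)(C)C)C(C)C | intermediate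
17 | tert-butyl (1S,5R,6S)-6-[(1E)-2-[(benzyloxy)methyl]-3-tert-butoxy-3-oxoprop-1-en-1-yl]-2-oxo-5-(propan-2-yl)cyclohexane-1-carboxylate | CC(C)[C@H]1CCC(=O)[C@@H](C(=O)OC(C)(C)C)[C@@H]1/C=C(\COCc2ccccc2)C(=O)OC(C)(C)C | intermediate
18 | tert-butyl (5R,6S)-6-[(1E)-2-[(benzyloxy)methyl]-3-tert-butoxy-3-oxoprop-1-en-1-yl]-5-(propan-2-yl)-2-[(trifluoromethanesulfonyl)oxy]cyclohex-1-ene-1-carboxylate | CC(C)[C@H]1CCC(OS(=O)(=O)C(F)(F)F)=C(C(=O)OC(C)(C)C)[C@@H]1/C=C(\COCc2ccccc2)C(=O)OC(C)(C)C | intermediate
19 | (tributylstannyl)methanol | CCCC[Sn](CCCC)(CCCC)CO | starting material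
20 | tert-butyl (5R,6S)-6-[(1E)-2-[(benzyloxy)methyl]-3-tert-butoxy-3-oxoprop-1-en-1-yl]-2-(hydroxymethyl)-5-(propan-2-yl)cyclohex-1-ene-1-carboxylate | CC(C)[C@H]1CCC(CO)=C(C(=O)OC(C)(C)C)[C@@H]1/C=C(\COCc2ccccc2)C(=O)OC(C)(C)C | intermediate
21 | (5R,6S)-6-[(1E)-2-[(benzyloxy)methyl]-2-carboxyethen-1-yl]-2-(hydroxymethyl)-5-(propan-2-yl)cyclohex-1-ene-1-carboxylic acid | CC(C)[C@H]1CCC(CO)=C(C(=O)O)[C@@H]1/C=C(\COCc2ccccc2)C(=O)O | intermediate (not isolated)
22 | (2E)-2-[(benzyloxy)methyl]-3-[(6R,7S)-1-oxo-6-(propan-2-yl)-1,3,4,5,6,7-hexahydro-2-benzofuran-7-yl]prop-2-enoic acid | OC(=O)/C(COCc1ccccc1)=C/[C@H]2C3=C(CC[C@@H]2C(C)C)COC3=O | intermediate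
23 | tert-butyl (1S,5R,6S)-6-[(1E)-2-[(benzyloxy)methyl]-3-tert-butoxy-3-oxoprop-1-en-1-yl]-2-methylidene-5-(propan-2-yl)cyclohexane-1-carboxylate | CC(C)[C@H]1CCC(=C)[C@@H](C(=O)OC(C)(C)C)[C@@H]1/C=C(\COCc2ccccc2)C(=O)OC(C)(C)C | intermediate
24 | tert-butyl (1S,2S,5R,6S)-6-[(1E)-2-[(benzyloxy)methyl]-3-tert-butoxy-3-oxoprop-1-en-1-yl]-2-hydroxy-2-(hydroxymethyl)-5-(propan-2-yl)cyclohexane-1-carboxylate | CC(C)[C@H]1CC[C@@](O)(CO)[C@@H](C(=O)OC(C)(C)C)[C@@H]1/C=C(\COCc2ccccc2)C(=O)OC(C)(C)C | intermediate
25 | (2E)-2-[(benzyloxy)methyl]-3-[(6R,7S)-1-oxo-6-(propan-2-yl)-1,3,4,5,6,7-hexahydro-2-benzofuran-7-yl]prop-2-enoic 2,4,6-trichlorobenzoic anhydride | O=C(OC(=O)/C(COCc1ccccc1)=C/[C@H]2C3=C(CC[C@@H]2C(C)C)COC3=O)c4c(Cl)cc(Cl)cc4Cl | intermediate (not isolated)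
26 | tert-butyl (1S,2S,5R,6S)-2-[({(2E)-2-[(benzyloxy)methyl]-3-[(6R,7S)-1-oxo-6-(propan-2-yl)-1,3,4,5,6,7-hexahydro-2-benzofuran-7-yl]prop-2-enoyl}oxy)methyl]-6-[(1E)-2-[(benzyloxy)methyl]-3-tert-butoxy-3-oxoprop-1-en-1-yl]-2-hydroxy-5-(propan-2-yl)cyclohexane-1-carboxylate | CC(C)[C@H]1CC[C@@](O)(COC(=O)/C(=C/[C@H]2C3=C(CC[C@@H]2C(C)C)COC3=O)COCc4ccccc4)[C@@H](C(=O)OC(C)(C)C)[C@@H]1/C=C(\COCc5ccccc5)C(=O)OC(C)(C)C | intermediate
27 | (1S,2S,5R,6S)-6-[(1E)-2-carboxy-3-hydroxyprop-1-en-1-yl]-2-hydroxy-2-[({(2E)-2-(hydroxymethyl)-3-[(6R,7S)-1-oxo-6-(propan-2-yl)-1,3,4,5,6,7-hexahydro-2-benzofuran-7-yl]prop-2-enoyl}oxy)methyl]-5-(propan-2-yl)cyclohexane-1-carboxylic acid | CC(C)[C@H]1CC[C@@](O)(COC(=O)/C(=C/[C@H]2C3=C(CC[C@@H]2C(C)C)COC3=O)CO)[C@@H](C(=O)O)[C@@H]1/C=C(\CO)C(=O)O | target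

**Step count and risks**

Total step count: 15. Longest linear sequence: 12 steps (steps 1–5, 7–11, 14, 15).

Steps most likely to fail:

Step 8 (Proposed new method). The phosphonium dienolate may be diverted into proton-shift isomerisation to a conjugated dienoate or into intermolecular oligomerisation instead of ring closure, and 1,2-induction at the new centre may be weak. The fallback uses known chemistry, sets out from acetal 8 and comes back at 17. Acetal 8 would be hydrolysed without oxidation (oxalic acid, wet acetone) to aldehyde 9, now isolated. N-Bromosuccinimide (EtOAc, rt) should brominate only the β-keto ester carbon to give bromo keto ester F1. A secondary-amine catalyst (α-methylproline, Et3N, CHCl3) should then make the same ring bond with reversed polarity: the enamine carbon of the aldehyde displaces the activated bromide (enamine-catalysed intramolecular α-alkylation of an aldehyde) to give formyl keto ester F2. Its formyl-bearing centre is enolisable and should settle in the trans diequatorial arrangement. Wittig olefination of F2 with ylide 13 (toluene, 80 °C) then gives 17.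

Step 7. Acylation of the β-keto ester enol by the acid chloride or the ketene under amine base may compete with ketene formation and capture by the ylide. The fallback sets out from acid 10 and comes back at 16. Acid 10 would be silylated twice (TBSOTf, Et3N, CH2Cl2) to bis-silyl compound F3, which masks the acidic methylene as a silyl enol ether. Oxalyl chloride with catalytic DMF should convert the silyl ester directly into acid chloride F4 under neutral conditions. Et3N then gives ketene F5, which ylide 13 traps as silyl enol ether allenoate F6. HF·pyridine in THF at 0 °C removes the enol silyl group and releases 16.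

Step 13. Facial selectivity of the osmylation on the exocyclic alkene may be low or reversed, and the diol may be hard to separate from its epimer. The fallback sets out from alkene 23 and comes back at 26, bypassing diol 24 and the esterification. Payne epoxidation (PhCN, H2O2, KHCO3, MeOH), whose bulky peroxyimidic acid is expected to attack from the equatorial side, would give spiro-epoxide F7. Union with acid 22 by carboxylate opening of the epoxide at its CH2 terminus (Cs2CO3 (0.5 equiv), DMF, 60 °C) then forms the ester bond and the tertiary alcohol of 26 in one step.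

**Further compounds**

F1 | step 8 | tert-butyl (6S)-2-bromo-7-methyl-3-oxo-6-(2-oxoethyl)octanoate (both C2 epimers) | O=CC[C@H](CCC(=O)C(Br)C(=O)OC(C)(C)C)C(C)C
F2 | step 8 | tert-butyl (1S,5R,6R)-6-formyl-2-oxo-5-(propan-2-yl)cyclohexane-1-carboxylate | CC(C)[C@H]1CCC(=O)[C@@H](C(=O)OC(C)(C)C)[C@@H]1C=O
F3 | step 7 | tert-butyl (6S)-3-[(tert-butyldimethylsilyl)oxy]-6-{2-[(tert-butyldimethylsilyl)oxy]-2-oxoethyl}-7-methyloct-2-enoate | CC(C)(C)[Si](C)(C)OC(=O)C[C@H](CCC(O[Si](C)(C)C(C)(C)C)=CC(=O)OC(C)(C)C)C(C)C
F4 | step 7 | tert-butyl (6S)-3-[(tert-butyldimethylsilyl)oxy]-6-(2-chloro-2-oxoethyl)-7-methyloct-2-enoate | ClC(=O)C[C@H](CCC(O[Si](C)(C)C(C)(C)C)=CC(=O)OC(C)(C)C)C(C)C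
F5 | step 7 | tert-butyl (6R)-3-[(tert-butyldimethylsilyl)oxy]-7-methyl-6-(2-oxoethenyl)oct-2-enoate | O=C=C[C@H](CCC(O[Si](C)(C)C(C)(C)C)=CC(=O)OC(C)(C)C)C(C)C
F6 | step 7 | di-tert-butyl (5R)-2-[(benzyloxy)methyl]-8-[(tert-butyldimethylsilyl)oxy]-5-(propan-2-yl)deca-2,3,8-trienedioate | CC(C)(C)OC(=O)C(COCc1ccccc1)=C=C[C@H](CCC(O[Si](C)(C)C(C)(C)C)=CC(=O)OC(C)(C)C)C(C)C
F7 | step 13 | tert-butyl 5-[(1E)-2-[(benzyloxy)methyl]-3-tert-butoxy-3-oxoprop-1-en-1-yl]-6-(propan-2-yl)-1-oxaspiro[2.5]octane-4-carboxylate (epoxide oxygen equatorial, ring centres as in 23) | CC(C)[C@H]1CC[C@@]2(CO2)[C@@H](C(=O)OC(C)(C)C)[C@@H]1/C=C(\COCc3ccccc3)C(=O)OC(C)(C)C
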